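The question is how much of the substrate that has reacted in each flask stands as target at the end, with side product B holding the rest.

| setting | gamma | zeta | theta | delta |
|---|---|---|---|---|
| substrate | 0.015 M | 0.015 M | 0.015 M | 0.015 M |
| reagent | 1.50 equiv | 1.50 equiv | 1.50 equiv | 1.50 equiv |
| temperature | 130 °C | 90 °C | 110 °C | 150 °C |
| time | 20 s | 20 s | 20 s | 20 s |

    2 reagent → side product A (k1 = 0.0103 M⁻¹ s⁻¹, Ea1 = 71.0 kJ mol⁻¹)
    substrate + target → side product B (k2 = 2.25 M⁻¹ s⁻¹, Ea2 = 49.0 kJ mol⁻¹)
    substrate + reagent → target (k3 = 1.42 M⁻¹ s⁻¹, Ea3 = 56.0 kJ mol⁻¹)
    (constants at 110 °C)

- percentages count the substrate that a species holds: one side product B counts as two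
- for a step with 2 of a species take k times the square, and two of it per event
- all constants are for 110 °C and move with temperature by the activation energies

* which flask leads in share of target in all that became target or side product B ("all alike" within 1.5 percentage points) (gamma / zeta / theta / delta / all alike)
* share of target in all that became target or side product B, gamma
* share of target in all that became target or side product B, zeta
* share of target in all that became target or side product B, theta
* share of target in all that became target or side product B, delta

Call km the constant of substrate + reagent → target and ks that of substrate + target → side product B. Two things here seem not to go together. The selectivity factor ks/km is 1.79 in zeta, larger than 1.29 in delta, so zeta favours the spoiling step more, yet zeta is the flask expected to lead in share of target.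

This reckoning freezes reagent. At the start of delta, reagent goes to target 29 times faster than to side product A, and the self-reaction has the higher activation energy, so this starting ratio stands higher in the colder flasks, the self-reaction is dropped and the making step is treated as pseudo-first-order. Conversion is taken as 1 − exp(−km[reagent]t) with [reagent] at its charge. Spoiling speeds substrate loss and falling reagent slows it, and these two errors are left to cancel.

Dividing the two rates removes time. Target gained per substrate converted is (1 − w)/(1 + w), where w is the spoiling rate over the making rate. To first order the share falls as 1 − z, and it is written here as 1/(1 + z), which has the same start and stays below 1. Here z is the spoilage number, ks[converted]/(km[reagent]), the rate ratio if the converted substrate stood wholly as target, with [reagent] held at its charge less half the converted substrate. Zeta is reckoned to convert 21.5%, which gives z = 0.277.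

| Flask | ks/km | Conversion | z | Share |
|---|---|---|---|---|
| gamma | 1.42 | 78.3% | 1.00 | 49.9% |
| zeta | 1.79 | 21.5% | 0.277 | 78.3% |
| theta | 1.58 | 47.2% | 0.592 | 62.8% |
| delta | 1.29 | 96.5% | 1.22 | 45.0% |

From zeta to delta the reckoned conversion grows 4.49 times while ks/km shrinks 1.39 times, so the reckoned z climbs with temperature and the reckoning puts zeta in the lead.

The forecast also names zeta, with 52.8% for gamma, 78.6% for zeta, 63.9% for theta and 48.5% for delta, reasoning “so little target has yet been consumed by substrate”.

The flasks give 52.3% in gamma, 78.5% in zeta, 63.8% in theta and 47.7% in delta, with zeta leading. Conversion at the end stands at 22.4% in zeta and 95.9% in delta. For delta with its substrate cut to 0.0060 M, equivalents and time held, the reckoning gives a conversion of 74.0% and z = 0.843. That z is still larger than the 0.277 of zeta, and it gives a share of 54.3%, while that flask ends at 56.4%.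

(The numbers are those of an exercise; the rest is arithmetic.)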